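**Retrosynthetic overview**
- The target is reached last by chelation-controlled cleavage of one ortho O-methyl ether; the aryl ketone is carried as its 2-hydroxy-6-methoxy form.
- Key disconnection: the C6–phenyl bond, made by a nickel-catalysed decarboxylative radical cross-coupling of a C6 N-acyloxyphthalimide with phenylzinc chloride, trans to the C1 aroyl group.
- The carboxyl that is traded for phenyl is also the second activating group of the dienophile: an enantioselective borate-catalysed [4+2] cycloaddition of a β-aroylacrylic active ester with (E)-β-ocimene sets C1 and C2.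
- Dienophile: Friedel–Crafts acylation of 1,2,3,5-tetramethoxybenzene (from phenol by tribromination, O-methylation and copper-catalysed methanolysis) with maleic anhydride. Diene: C2-prenylation of 3-methyl-3-sulfolene, then SO2 extrusion.
- Ring order: both benzene rings are bought (phenol, phenylmagnesium bromide); the cyclohexene is the only ring formed (cycloaddition step).

Locants used below: cyclohexene C1 carries the aroyl group, C2 the prenyl (3-methylbut-2-en-1-yl) group, C3 the methyl group, C6 the phenyl (or carboxyl) group. VANOL = 3,3'-diphenyl-[2,2'-binaphthalene]-1,1'-diol.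

The route is written for the VANOL enantiomer whose borate delivers the (1R,5S,6R) adduct 12.

**Route**

Step 1
Reactants: 1 phenol
Product: 2 2,4,6-tribromophenol
Conditions: Br2 (3.1 equiv), H2O, 20 °C
Reagents that add atoms: bromine, BrBr
Why: Electrophilic aromatic bromination of the strongly activated phenol stops cleanly at the 2,4,6-tribromide, which marks the three carbons that will carry oxygen.

Step 2
Reactants: 2 2,4,6-tribromophenol
Product: 3 1,3,5-tribromo-2-methoxybenzene
Conditions: MeI, K2CO3, acetone, reflux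
Reagents that add atoms: iodomethane, CI
Why: Williamson ether synthesis (SN2 of the phenoxide on iodomethane) installs the future 3'-methoxy group and removes the acidic proton before the copper step.

Step 3
Reactants: 3 1,3,5-tribromo-2-methoxybenzene
Product: 4 1,2,3,5-tetramethoxybenzene
Conditions: NaOMe (12 equiv), CuBr (0.3 equiv), MeOH/DMF, 110 °C
Reagents that add atoms: sodium methoxide, [Na+].[O-]C
Why: Copper-catalysed Ullmann-type C–O coupling replaces all three aryl bromides by methoxide and gives the symmetrical tetramethyl ether.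

Step 4
Reactants: 4 1,2,3,5-tetramethoxybenzene; 5 maleic anhydride
Product: 6 (2E)-4-(2-hydroxy-3,4,6-trimethoxyphenyl)-4-oxobut-2-enoic acid
Conditions: AlCl3 (3 equiv), CH2Cl2, 0 → 25 °C; then ice/aq. HCl
Reagents that add atoms: none
Why: Friedel–Crafts acylation by the AlCl3-activated anhydride can only occur at the two equivalent free ring positions and gives the β-aroylacrylic acid as the E alkene under the acidic conditions, while the aluminium chelate of the new ketone cleaves the more crowded ortho methyl ether (the one flanked by a second methoxy group).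

Step 5
Reactants: 6 (2E)-4-(2-hydroxy-3,4,6-trimethoxyphenyl)-4-oxobut-2-enoic acid
Product: 7 1,3-dioxoisoindolin-2-yl (2E)-4-(2-hydroxy-3,4,6-trimethoxyphenyl)-4-oxobut-2-enoate
Conditions: N-hydroxyphthalimide, N,N'-diisopropylcarbodiimide, CH2Cl2, 0 → 25 °C
Reagents that add atoms: N-hydroxyphthalimide, ON1C(=O)c2ccccc2C1=O
Why: Carbodiimide-mediated esterification gives the N-acyloxyphthalimide that serves both as second activating group of the dienophile and as radical precursor, the ketone-chelated phenol being too weakly nucleophilic to compete.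

Step 6
Reactants: 8 3-methyl-2,5-dihydrothiophene 1,1-dioxide (3-methyl-3-sulfolene); 9 1-bromo-3-methylbut-2-ene
Product: 10 3-methyl-2-(3-methylbut-2-en-1-yl)-2,5-dihydrothiophene 1,1-dioxide (racemic)
Conditions: LiN(SiMe3)2 (1.1 equiv, added to 8 + 9), THF/DMPU, −78 °C
Reagents that add atoms: none
Why: Alkylation of the sulfone α-carbanion trapped in situ by the allylic bromide takes place at C2 next to the methyl-bearing carbon, as established for 3-methyl-3-sulfolene, and the racemic stereocentre is erased in the next step.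

Step 7
Reactants: 10 3-methyl-2-(3-methylbut-2-en-1-yl)-2,5-dihydrothiophene 1,1-dioxide
Product: 11 (3E)-3,7-dimethylocta-1,3,6-triene ((E)-β-ocimene)
Conditions: toluene, 110 °C, N2 sweep
Reagents that add atoms: none
Why: Thermal cheletropic extrusion of SO2 is disrotatory and turns the C2 substituent outward, so only the E-configured 1,3-diene is formed.

Step 8
Reactants: 7 1,3-dioxoisoindolin-2-yl (2E)-4-(2-hydroxy-3,4,6-trimethoxyphenyl)-4-oxobut-2-enoate; 11 (3E)-3,7-dimethylocta-1,3,6-triene
Product: 12 1,3-dioxoisoindolin-2-yl (1R,5S,6R)-6-(2-hydroxy-3,4,6-trimethoxybenzoyl)-4-methyl-5-(3-methylbut-2-en-1-yl)cyclohex-3-ene-1-carboxylate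
Conditions: B(OPh)3 (0.2 equiv), VANOL (0.2 equiv, enantiomer chosen for (1R,5S,6R)-12), 4 Å molecular sieves, PhCF3, 0 → 25 °C; 11 (2 equiv)
Reagents that add atoms: none
Why: Proposed new method: the 2'-hydroxy ketone should bind the chiral VANOL borate as a phenoxide–carbonyl chelate just as 2'-hydroxychalcones do, so that in this Diels–Alder reaction the ketone-activated dienophile joins its ester-bearing carbon to the unsubstituted diene terminus with the chelated aroyl group endo (C1/C2 cis, C1/C6 trans from the E alkene) and with one face shielded by the ligand, the closest known reaction being the enantioselective borate-mediated cycloaddition of 2'-hydroxychalcones with acyclic 1,3-dienes.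

Step 9
Reactants: 12 1,3-dioxoisoindolin-2-yl (1R,5S,6R)-6-(2-hydroxy-3,4,6-trimethoxybenzoyl)-4-methyl-5-(3-methylbut-2-en-1-yl)cyclohex-3-ene-1-carboxylate; 13 phenylmagnesium bromide
Product: 15 (2-hydroxy-3,4,6-trimethoxyphenyl)[(1R,2S,6R)-3-methyl-2-(3-methylbut-2-en-1-yl)-6-phenylcyclohex-3-en-1-yl]methanone, via phenylzinc chloride 14 (not isolated)
Conditions: 13 (4 equiv), ZnCl2, THF, 0 °C; then 12, NiCl2(dme) (0.3 equiv), 4,4'-di-tert-butyl-2,2'-bipyridine (0.6 equiv), THF/DMF, 25 °C
Reagents that add atoms: none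
Why: Nickel-catalysed decarboxylative Negishi-type arylation of the redox-active ester, in which single-electron reduction expels CO2 and phthalimide to give the secondary C6 radical that is captured by the phenylnickel species and coupled on the ring face opposite the neighbouring aroyl group, so phenyl ends up trans to C1 and trans to the C2 prenyl group (6R).

Step 10
Reactants: 15 (2-hydroxy-3,4,6-trimethoxyphenyl)[(1R,2S,6R)-3-methyl-2-(3-methylbut-2-en-1-yl)-6-phenylcyclohex-3-en-1-yl]methanone
Product: 16 (2,6-dihydroxy-3,4-dimethoxyphenyl)[(1R,2S,6R)-3-methyl-2-(3-methylbut-2-en-1-yl)-6-phenylcyclohex-3-en-1-yl]methanone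
Conditions: BCl3 (3 equiv), CH2Cl2, −78 → 0 °C; then aq. NaHCO3
Reagents that add atoms: none
Why: Chelation-directed Lewis-acid cleavage of an aryl methyl ether, in which boron held at the ketone oxygen activates only the methoxy group ortho to the carbonyl for attack of chloride on its methyl group, leaving the 3'- and 4'-methoxy groups, both trisubstituted alkenes and the three stereocentres (C1 already in its thermodynamically preferred arrangement) untouched.

**Compound list**
1 | phenol | Oc1ccccc1 | starting material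
2 | 2,4,6-tribromophenol | Oc1c(Br)cc(Br)cc1Br | intermediate
3 | 1,3,5-tribromo-2-methoxybenzene | COc1c(Br)cc(Br)cc1Br | intermediate
4 | 1,2,3,5-tetramethoxybenzene | COc1cc(OC)c(OC)c(OC)c1 | intermediate
5 | maleic anhydride (furan-2,5-dione) | O=C1OC(=O)C=C1 | starting material
6 | (2E)-4-(2-hydroxy-3,4,6-trimethoxyphenyl)-4-oxobut-2-enoic acid | OC(=O)/C=C/C(=O)c1c(O)c(OC)c(OC)cc1OC | intermediate
7 | 1,3-dioxoisoindolin-2-yl (2E)-4-(2-hydroxy-3,4,6-trimethoxyphenyl)-4-oxobut-2-enoate | O=C(/C=C/C(=O)c1c(O)c(OC)c(OC)cc1OC)ON1C(=O)c2ccccc2C1=O | intermediate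
8 | 3-methyl-2,5-dihydrothiophene 1,1-dioxide (3-methyl-3-sulfolene) | CC1=CCS(=O)(=O)C1 | starting material
9 | 1-bromo-3-methylbut-2-ene (prenyl bromide) | CC(C)=CCBr | starting material
10 | 3-methyl-2-(3-methylbut-2-en-1-yl)-2,5-dihydrothiophene 1,1-dioxide (racemic) | CC(C)=CCC1C(C)=CCS1(=O)=O | intermediate
11 | (3E)-3,7-dimethylocta-1,3,6-triene ((E)-β-ocimene) | C=C/C(C)=C/CC=C(C)C | intermediate
12 | 1,3-dioxoisoindolin-2-yl (1R,5S,6R)-6-(2-hydroxy-3,4,6-trimethoxybenzoyl)-4-methyl-5-(3-methylbut-2-en-1-yl)cyclohex-3-ene-1-carboxylate | COc1cc(OC)c(C(=O)[C@@H]2[C@H](CC=C(C)C)C(C)=CC[C@H]2C(=O)ON2C(=O)c3ccccc3C2=O)c(O)c1OC | intermediate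
13 | phenylmagnesium bromide | Br[Mg]c1ccccc1 | starting material
14 | phenylzinc chloride | Cl[Zn]c1ccccc1 | intermediate
15 | (2-hydroxy-3,4,6-trimethoxyphenyl)[(1R,2S,6R)-3-methyl-2-(3-methylbut-2-en-1-yl)-6-phenylcyclohex-3-en-1-yl]methanone | COc1cc(OC)c(C(=O)[C@@H]2[C@H](CC=C(C)C)C(C)=CC[C@H]2c2ccccc2)c(O)c1OC | intermediate
16 | (2,6-dihydroxy-3,4-dimethoxyphenyl)[(1R,2S,6R)-3-methyl-2-(3-methylbut-2-en-1-yl)-6-phenylcyclohex-3-en-1-yl]methanone | COc1cc(O)c(C(=O)[C@@H]2[C@H](CC=C(C)C)C(C)=CC[C@H]2c2ccccc2)c(O)c1OC | target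

**Step count**
Total steps: 10. Longest linear sequence: 8 (steps 1–5, 8, 9, 10; steps 6–7 build the diene).

**Steps most likely to fail, with fallbacks**

Step 9 (highest risk). The secondary C6 radical lies 1,3 to the pseudo-axial prenyl group and can close 5-exo onto it (bridged bicyclo[3.2.1]octenyl by-products) before nickel captures it. Approach next to the aroyl group may also erode the trans selectivity. The high NiCl2(dme) loading and concentrated phenylzinc chloride are chosen to favour capture. Fallback (no alkene within reach of the C6 radical; the prenyl group is built afterwards): set out from 8 and 7. Alkylate 8 with methyl bromoacetate (LiN(SiMe3)2, THF/DMPU, −78 °C) to methyl 2-(3-methyl-1,1-dioxido-2,5-dihydrothiophen-2-yl)acetate F1. Extrude SO2 (toluene, 110 °C) to methyl (3E)-4-methylhexa-3,5-dienoate F2. Run the cycloaddition of step 8 with 7 to 1,3-dioxoisoindolin-2-yl (1R,5S,6R)-6-(2-hydroxy-3,4,6-trimethoxybenzoyl)-5-(2-methoxy-2-oxoethyl)-4-methylcyclohex-3-ene-1-carboxylate F3. Arylate as in step 9 to methyl 2-[(1S,5R,6R)-6-(2-hydroxy-3,4,6-trimethoxybenzoyl)-2-methyl-5-phenylcyclohex-2-en-1-yl]acetate F4. Saponify (LiOH, THF/H2O) to 2-[(1S,5R,6R)-6-(2-hydroxy-3,4,6-trimethoxybenzoyl)-2-methyl-5-phenylcyclohex-2-en-1-yl]acetic acid F5. Activate with N-hydroxyphthalimide and N,N'-diisopropylcarbodiimide to 1,3-dioxoisoindolin-2-yl 2-[(1S,5R,6R)-6-(2-hydroxy-3,4,6-trimethoxybenzoyl)-2-methyl-5-phenylcyclohex-2-en-1-yl]acetate F6, and couple this in the same flask with (2-methylprop-1-en-1-yl)zinc chloride (Ni(acac)2, 2,2'-bipyridine, THF/DMF). This decarboxylative alkenylation creates the prenyl group and comes back to the route at 15.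

Step 8. The borate catalyst has not been used with this dienophile class. Uncatalysed background reaction of the doubly activated alkene, endo/exo leakage, or oxa-Michael closure of the 2'-hydroxy enone to a chromanone could lower ee and yield. Fallback (resolution instead of asymmetric catalysis): set out from 6 and 11. Heat them together (toluene, 60 °C; the hydrogen-bonded aryl ketone remains the stronger director) to rac-(1R,5S,6R)-6-(2-hydroxy-3,4,6-trimethoxybenzoyl)-4-methyl-5-(3-methylbut-2-en-1-yl)cyclohex-3-ene-1-carboxylic acid F7. Crystallise 1-phenylethan-1-aminium (1R,5S,6R)-6-(2-hydroxy-3,4,6-trimethoxybenzoyl)-4-methyl-5-(3-methylbut-2-en-1-yl)cyclohex-3-ene-1-carboxylate F8, using whichever amine enantiomer leads to crystals of the (1R,5S,6R) series. Liberate with dilute HCl (1R,5S,6R)-6-(2-hydroxy-3,4,6-trimethoxybenzoyl)-4-methyl-5-(3-methylbut-2-en-1-yl)cyclohex-3-ene-1-carboxylic acid F9. Esterify it with N-hydroxyphthalimide (N,N'-diisopropylcarbodiimide, CH2Cl2), which comes back to the route at 12.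

Step 10. The second ortho ether is slower to cleave than the first, and BCl3 or the HCl it releases may attack the trisubstituted alkenes or the 3'-methoxy group. Fallback (deprotect before any acid-sensitive alkene is present): set out from 6. Cleave its remaining ortho ether with BBr3 (CH2Cl2, −78 → 0 °C) to (2E)-4-(2,6-dihydroxy-3,4-dimethoxyphenyl)-4-oxobut-2-enoic acid F10. Convert it as in step 5 into 1,3-dioxoisoindolin-2-yl (2E)-4-(2,6-dihydroxy-3,4-dimethoxyphenyl)-4-oxobut-2-enoate F11. Run the cycloaddition of step 8 with 11 to 1,3-dioxoisoindolin-2-yl (1R,5S,6R)-6-(2,6-dihydroxy-3,4-dimethoxybenzoyl)-4-methyl-5-(3-methylbut-2-en-1-yl)cyclohex-3-ene-1-carboxylate F12. Arylate as in step 9 (two more equivalents of phenylzinc chloride for the second phenol), which comes back to the route at 16.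

**Further compounds**
F1 | step 9 | methyl 2-(3-methyl-1,1-dioxido-2,5-dihydrothiophen-2-yl)acetate (racemic) | COC(=O)CC1C(C)=CCS1(=O)=O
F2 | step 9 | methyl (3E)-4-methylhexa-3,5-dienoate | COC(=O)C/C=C(C)/C=C
F3 | step 9 | 1,3-dioxoisoindolin-2-yl (1R,5S,6R)-6-(2-hydroxy-3,4,6-trimethoxybenzoyl)-5-(2-methoxy-2-oxoethyl)-4-methylcyclohex-3-ene-1-carboxylate | COc1cc(OC)c(C(=O)[C@@H]2[C@H](CC(=O)OC)C(C)=CC[C@H]2C(=O)ON2C(=O)c3ccccc3C2=O)c(O)c1OC
F4 | step 9 | methyl 2-[(1S,5R,6R)-6-(2-hydroxy-3,4,6-trimethoxybenzoyl)-2-methyl-5-phenylcyclohex-2-en-1-yl]acetate | COc1cc(OC)c(C(=O)[C@@H]2[C@H](CC(=O)OC)C(C)=CC[C@H]2c2ccccc2)c(O)c1OC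
F5 | step 9 | 2-[(1S,5R,6R)-6-(2-hydroxy-3,4,6-trimethoxybenzoyl)-2-methyl-5-phenylcyclohex-2-en-1-yl]acetic acid | COc1cc(OC)c(C(=O)[C@@H]2[C@H](CC(O)=O)C(C)=CC[C@H]2c2ccccc2)c(O)c1OC
F6 | step 9 | 1,3-dioxoisoindolin-2-yl 2-[(1S,5R,6R)-6-(2-hydroxy-3,4,6-trimethoxybenzoyl)-2-methyl-5-phenylcyclohex-2-en-1-yl]acetate | COc1cc(OC)c(C(=O)[C@@H]2[C@H](CC(=O)ON3C(=O)c4ccccc4C3=O)C(C)=CC[C@H]2c2ccccc2)c(O)c1OC
F7 | step 8 | rac-(1R,5S,6R)-6-(2-hydroxy-3,4,6-trimethoxybenzoyl)-4-methyl-5-(3-methylbut-2-en-1-yl)cyclohex-3-ene-1-carboxylic acid (racemate, both enantiomers written) | COc1cc(OC)c(C(=O)[C@@H]2[C@H](CC=C(C)C)C(C)=CC[C@H]2C(O)=O)c(O)c1OC.COc1cc(OC)c(C(=O)[C@H]2[C@@H](CC=C(C)C)C(C)=CC[C@@H]2C(O)=O)c(O)c1OC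
F8 | step 8 | 1-phenylethan-1-aminium (1R,5S,6R)-6-(2-hydroxy-3,4,6-trimethoxybenzoyl)-4-methyl-5-(3-methylbut-2-en-1-yl)cyclohex-3-ene-1-carboxylate (one enantiomer of the amine, whose configuration the SMILES omits) | COc1cc(OC)c(C(=O)[C@@H]2[C@H](CC=C(C)C)C(C)=CC[C@H]2C([O-])=O)c(O)c1OC.CC([NH3+])c1ccccc1
F9 | step 8 | (1R,5S,6R)-6-(2-hydroxy-3,4,6-trimethoxybenzoyl)-4-methyl-5-(3-methylbut-2-en-1-yl)cyclohex-3-ene-1-carboxylic acid | COc1cc(OC)c(C(=O)[C@@H]2[C@H](CC=C(C)C)C(C)=CC[C@H]2C(O)=O)c(O)c1OC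
F10 | step 10 | (2E)-4-(2,6-dihydroxy-3,4-dimethoxyphenyl)-4-oxobut-2-enoic acid | OC(=O)/C=C/C(=O)c1c(O)c(OC)c(OC)cc1O
F11 | step 10 | 1,3-dioxoisoindolin-2-yl (2E)-4-(2,6-dihydroxy-3,4-dimethoxyphenyl)-4-oxobut-2-enoate | O=C(/C=C/C(=O)c1c(O)c(OC)c(OC)cc1O)ON1C(=O)c2ccccc2C1=O
F12 | step 10 | 1,3-dioxoisoindolin-2-yl (1R,5S,6R)-6-(2,6-dihydroxy-3,4-dimethoxybenzoyl)-4-methyl-5-(3-methylbut-2-en-1-yl)cyclohex-3-ene-1-carboxylate | COc1cc(O)c(C(=O)[C@@H]2[C@H](CC=C(C)C)C(C)=CC[C@H]2C(=O)ON2C(=O)c3ccccc3C2=O)c(O)c1OC
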